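**Retrosynthetic overview**

1. The target is the all-trans oxolane (2S,3R,4S; ring numbered O1, C2 aryl, C3 CH2OH, C4 aroyl). C2 (benzylic ether of a p-hydroxyaryl) and C4 (α to the ketone) can be equilibrated to trans, so only C3 has to be set absolutely.
2. Oxolane ⇒ acyclic keto-triol 8 by C2–O1 closure through a p-quinone methide, plus epimerisation at C4. This is the only ring formed, and it is formed last.
3. Keto-triol 8 ⇒ C2-symmetric tetraol 7 by a single benzylic oxidation, which removes the C2 axis.
4. Tetraol 7 ⇒ achiral, symmetric succinaldehyde plus two protected syringaldehydes by a two-directional L-proline aldol that sets both CH(CH2OH) centres.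

Assumption: succinaldehyde is not reliably stocked, so it is made fresh from commercial 2,5-dimethoxytetrahydrofuran (Step 2).

**Route**

Step 1
Reactants: 1 syringaldehyde; 2 pivaloyl chloride
Product: 3 4-formyl-2,6-dimethoxyphenyl pivalate
Conditions: PivCl (1.2 equiv), Et3N, DMAP (cat.), CH2Cl2, 0 °C → rt
Reagents that add atoms: pivaloyl chloride, CC(C)(C)C(=O)Cl (reactant 2)
Why: O-acylation of the phenol; the pivalate survives amine catalysis and borohydride and turns the electron-rich aldehyde into an electron-poor aldol acceptor; no stereocentre.

Step 2
Reactants: 4 2,5-dimethoxytetrahydrofuran (cis/trans mixture)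
Product: 5 succinaldehyde (butanedial)
Conditions: H2O, 90 °C; MeOH/H2O removed, distilled, used immediately
Reagents that add atoms: water, O
Why: thermal hydrolysis of the cyclic bis-acetal is the standard way to liberate monomeric succinaldehyde; no stereocentre.

Step 3
Reactants: 5 succinaldehyde; 3 4-formyl-2,6-dimethoxyphenyl pivalate (3 equiv used, 2 incorporated)
Product: 6 (1R,2R,3R,4R)-2,3-bis(hydroxymethyl)-1,4-bis[3,5-dimethoxy-4-(pivaloyloxy)phenyl]butane-1,4-diol (carbinol centres C1/C4 drawn for the anti,anti adduct; their configuration is irrelevant later)
Conditions: L-proline (20 mol %), DMF, 4 °C, 5 added by syringe pump over 24 h, then 24 h; then NaBH4, MeOH, 0 °C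
Reagents that add atoms: none (NaBH4 adds H only)
Why: Proposed new method: a two-directional enamine cross-aldol in which each α-CH2 of succinaldehyde reacts once with the non-enolisable aryl aldehyde through the proline (E)-enamine / carboxylic-acid-directed (Houk–List) transition state, giving the same sense at both α-carbons (S as aldehydes, which becomes 2R,3R after reduction); the first adduct rests as a lactol whose remaining α-branched CHO does not re-enolise, the C2 product is enriched in ee because mismatches end up in the separable meso diastereomer, and in-situ NaBH4 freezes the α-centres; the closest known chemistry is the proline-catalysed aldehyde–aldehyde cross-aldol with aromatic acceptors and the proline-catalysed Mannich/Michael annulations and aldol dimerisation of succinaldehyde.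

Step 4
Reactants: 6
Product: 7 (1R,2R,3R,4R)-1,4-bis(4-hydroxy-3,5-dimethoxyphenyl)-2,3-bis(hydroxymethyl)butane-1,4-diol
Conditions: K2CO3, MeOH, 40 °C; neutral work-up
Reagents that add atoms: none
Why: methanolysis (transesterification) of the two aryl pivalates; basic conditions do not ionise the p-hydroxybenzylic alcohols and no stereocentre is touched.

Step 5
Reactants: 7
Product: 8 (2R,3R,4R)-4-hydroxy-1,4-bis(4-hydroxy-3,5-dimethoxyphenyl)-2,3-bis(hydroxymethyl)butan-1-one
Conditions: DDQ (1.0 equiv), 1,4-dioxane, rt; unreacted 7 recovered and recycled
Reagents that add atoms: none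
Why: DDQ dehydrogenation of a p-hydroxybenzylic alcohol (hydride abstraction through a dearomatised quinonoid intermediate) gives the aryl ketone and leaves primary alcohols alone; the two carbinols are homotopic, so oxidising either one gives the same compound and removes the C2 axis; the oxidised ring is then deactivated, but the other carbinol is not, so roughly statistical mono-oxidation (about 45–50 %) is expected.

Step 6
Reactants: 8
Product: 9 the target, (4-hydroxy-3,5-dimethoxyphenyl)[(2S,3R,4S)-2-(4-hydroxy-3,5-dimethoxyphenyl)-3-(hydroxymethyl)oxolan-4-yl]methanone
Conditions: TsOH·H2O (10 mol %), MeCN, 40 °C; then K2CO3, MeOH, 40 °C (one pot)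
Reagents that add atoms: none (loss of H2O)
Why: acid ionises the remaining p-hydroxybenzylic alcohol to a p-quinone methide, and 5-exo oxa-1,6-addition of the CH2OH α to the ketone closes the oxolane and rearomatises (the other CH2OH could only give an oxetane); this closure is reversible, so C2 settles trans to C3, and the base stage epimerises the α-keto centre C4 (initially cis, not isolated) to the all-trans isomer, while C3 from Step 3 is not enolisable and is retained.

**Compound list**

1 | syringaldehyde | COc1cc(C=O)cc(OC)c1O | starting material
2 | pivaloyl chloride | CC(C)(C)C(=O)Cl | starting material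
3 | 4-formyl-2,6-dimethoxyphenyl pivalate | COc1cc(C=O)cc(OC)c1OC(=O)C(C)(C)C | intermediate
4 | 2,5-dimethoxytetrahydrofuran | COC1CCC(OC)O1 | starting material
5 | succinaldehyde | O=CCCC=O | intermediate
6 | (1R,2R,3R,4R)-tetraol bis-pivalate | COc1cc(cc(OC)c1OC(=O)C(C)(C)C)[C@H](O)[C@@H](CO)[C@H](CO)[C@@H](O)c1cc(OC)c(OC(=O)C(C)(C)C)c(OC)c1 | intermediate
7 | (1R,2R,3R,4R)-tetraol, free phenols | COc1cc(cc(OC)c1O)[C@H](O)[C@@H](CO)[C@H](CO)[C@@H](O)c1cc(OC)c(O)c(OC)c1 | intermediate
8 | (2R,3R,4R)-keto-triol | COc1cc(cc(OC)c1O)C(=O)[C@@H](CO)[C@H](CO)[C@@H](O)c1cc(OC)c(O)c(OC)c1 | intermediate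
9 | target, (2S,3R,4S)-oxolane | COc1cc(C(=O)[C@@H]2CO[C@H](c3cc(OC)c(O)c(OC)c3)[C@H]2CO)cc(OC)c1O | target

**Totals**

Total steps: 6. Longest linear sequence: 5 (1 → 3 → 6 → 7 → 8 → 9).

**Steps most likely to fail, with fallbacks**

1. Step 3, the two-directional proline aldol. Risks are succinaldehyde self-aldol and oligomerisation, a stalled second aldol, and dehydration of the adduct. Fallback: make the same (2R,3R) tetraol by a different bond construction. Oxidatively dimerise ethyl 3-aryl-3-oxopropanoate to the symmetric diethyl 2,3-bis(aroyl)succinate, reduce both ketones by Ru–TsDPEN transfer hydrogenation with dynamic kinetic resolution to the C2-symmetric dilactone, then LiAlH4.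
2. Step 5, the mono-oxidation. Risks are the statistical mixture with diketone, and quinone-methide side reactions of the free p-hydroxybenzylic alcohols. Fallback: differentiate the two ends before oxidation by running the two aldols sequentially with differently protected aldehydes (pivalate first, allyl ether second). Only one phenol is then unmasked, and only that benzylic alcohol is oxidisable by DDQ.
3. Step 6, cyclisation and equilibration. Risks are dehydration or ketalisation of the β-hydroxy ketone under acid, and slow C4 epimerisation once the ketone-ring phenol is deprotonated. Fallback: reverse the order of ring formation and oxidation. Cyclise tetraol 7 under acid to the furofuran (both benzylic ethers closed), open one ring oxidatively with DDQ/H2O to the cis keto-alcohol, then epimerise C2 and C4 on the monocyclic oxolane.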